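## Structural features

The target is an achiral dihydrochalcone built from three benzene rings. Ring A carries four contiguous substituents: the acyl group at C1', a methyl ether at C2', a benzyl group at C3' and a free hydroxyl at C4'; C5' and C6' bear hydrogen. Ring A is joined through the C7 ketone and the C8–C9 chain to the unsubstituted phenyl ring B, and through the C10 methylene at C3' to ring C, a 2-hydroxyphenyl ring. There is no stereocenter, so no stereochemical relationship has to be set or protected. The fragile groups are the two free phenols (oxidation, ionization at the doubly benzylic C10), the enolizable aryl ketone, and the C2' methyl ether, which lies ortho to the carbonyl and is exposed to chelating Lewis acids. The real difficulty is regiochemical: the C3' benzyl group sits between two oxygens that must end up different (ether at C2', phenol at C4'), and ring C is a second electron-rich phenol that would compete in any electrophilic substitution. The key step uses the fact that ring A is a resorcinol monomethyl ether with the ether ortho and the hydroxyl para to the C7 carbonyl, next to two adjacent unsubstituted carbons (C5', C6'). This is the substitution pattern that a 1,1-dimethoxy-3-silyloxybuta-1,3-diene delivers on cycloaddition with a terminal acetylenic ketone.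

## Logic of the disconnections

17 to 16: only the O–Si bond on the ring C oxygen is cut. That oxygen must be masked while strong bases and silyl electrophiles are used. A silyl ether is removed by fluoride without touching the ketone, the C2' ether or the C4' phenol, so the end of the route is one mild step.

16 to 9 and 13: C1'–C2' and C5'–C6' are cut, after formally adding methanol back across ring A and a silyl group back onto the C4' oxygen. Ring A is thereby traded for two acyclic pieces. All four substituents and the distinction between the two oxygens are already written into 9, so no substitution chemistry on an aromatic ring is needed. The forward step must be regioselective (C5' to C6') and must aromatize by losing exactly one of the two methoxy groups on C2'.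

13 to 12, then to 10 and 11: the C7 oxidation level is adjusted, then the C7–C(sp) bond is cut. This gives two commercial reagents. The forward demand is an oxidation mild enough for a terminal ynone.

9 to 8: the enol O–Si bond is cut; C5' is the acetyl methyl group of 8. This turns a hydrolytically labile diene into a storable push-pull alkene. The forward step needs kinetic deprotonation at that methyl group only.

8 to 5 and 6, through 7: the C3'–C4' bond is cut (C-acylation of the ketene acetal carbon), and one C–O bond is restored at the future C2' (elimination of methanol from the ortho ester). 6 supplies C4' and C5'. The gain is that the ketene acetal oxidation level is stored in 5, a stable compound. The forward step must generate 7 and acylate it on carbon before it is protonated or demethylated.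

5 to 3, through 4: the three C–O bonds of the ortho ester are traced back to a primary amide. An amide, unlike an ester, is alkylated cleanly on oxygen, and the resulting imidate salt is alcoholyzed as in a Pinner reaction. This avoids the O-methylation of an ester enolate, which is not dependable. The forward step must stay mild enough for the aryl silyl ether.

3 to 2, then to 1: the O–Si bond and then the amide C–N bond are cut, which closes the lactone. 1 already contains ring C, C10, C3' and the future C2' in the correct order, and its aryl ester is opened by ammonia without a catalyst.

## Other disconnections considered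

Alternative 1: The cut is at C1'–C7 and C7–C8, so the ketone carbon is supplied by carbon monoxide A4.
- Forward step: aryl iodide A2, A4 and the alkylborane A3 are joined by PdCl2(PPh3)2 and K3PO4 to give the bis(methoxymethyl) ether A1. The sequence is oxidative addition of zerovalent palladium into the carbon–iodine bond, CO insertion, transfer of the alkyl group from boron, and reductive elimination.
- In its favour: the side chain is attached late and convergently from a trivial borane. The catalytic cycle is well understood and tolerant of ethers. On predictability of the key step itself this alternative is the better of the two, since it does not depend on a crowded, hydrolysis-sensitive diene. The endgame (acid removal of two acetals) is one step, equal to the chosen plan.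
- Against it here: it does not address the structural problem. A2 is the same contiguously tetrasubstituted ring with two differentiated oxygens, and it must additionally be iodinated at C1' rather than at C5' or on ring C, all of which are activated. Direct coupling without CO insertion and β-hydride loss from the alkylpalladium intermediate are competing channels.
- Step economy: the chosen plan creates the substitution pattern in the ring-forming step, whereas A2 would probably need more steps than 9 does.

Alternative 2: The cut is at C2'–C3', C4'–C5' and C1'–C2'.
- Forward step: irradiation of the diazoketone A6 triggers a Wolff rearrangement to a vinylketene. This adds [2+2] to the siloxyalkyne A7; four-electron ring opening, six-electron ring closure and tautomerization then give phenol A5.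
- In its favour: the regiochemistry follows from connectivity and not from orbital coefficients, and the C3' substituent is simply the alkyne substituent. On regiochemical security this alternative is at least the equal of the chosen plan, and on tolerance of the crowded C3' position it is probably the better. The two oxygens also emerge differentiated, which is equal to the chosen plan.
- Against it here: the oxygen that emerges free (C2') still has to be methylated between two ortho substituents. C7 cannot be a ketone during the ketene chemistry, so it is carried as a protected carbinol, a stereocenter that is made only to be destroyed. After the key step come methylation, removal of three silyl groups and an oxidation next to free phenols, against one step in the chosen plan.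
- Step economy: A6 and A7 each require several steps, and the photochemical step limits scale. The chosen plan is clearly shorter.

Alternative 3: The cut is at C5'–C6' and C3'–C4'.
- Forward step: pyrone A9 acts as the diene toward ketene bis(trimethylsilyl) acetal A10 in hot toluene. The bicyclic adduct loses CO2 and then Me3SiOH, giving A8 with the C4' hydroxyl free after work-up.
- In its favour: the ketone, the C2' ether and the benzyl group are all present before the ring is formed, and the methoxy group never has to be distinguished from a leaving group. On oxygen differentiation this is equal to the chosen plan, and on handling it is the better, because no silyl dienol ether or terminal ynone is involved. Loss of CO2 makes the aromatization irreversible. One deprotection remains, equal to the chosen plan.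
- Against it here: 2-pyrones are reluctant dienes. The C4 methoxy group makes A9 more electron-rich while the dienophile is itself electron-rich. The new C3'–C4' bond is formed at the pyrone carbon that carries the benzyl group, whereas in the chosen plan the benzyl group sits on a non-bonding diene carbon. The final hydrogenolysis of the benzyl ether over Pd/C must spare an aryl ketone, which fluoride cleavage does not threaten.
- Step economy: a 6-unsubstituted 5-acyl-3-benzyl-4-methoxypyrone is not a standard building block and would probably cost more steps than 9.

Key step: step 8

Remark on the chemistry: 12 is made and used as the racemate because its only stereocenter is erased in step 7; 7 and 9 are assumed to be handled under anhydrous, acid-free conditions and carried forward without chromatography.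

## Route

Step 1
Reactants: 1 dihydrocoumarin (3,4-dihydro-2H-chromen-2-one)
Product: 2 3-(2-hydroxyphenyl)propanamide
Conditions: NH3 (saturated in MeOH), rt
Reagents that add atoms: ammonia, N
Why: Aminolysis of an aryl ester: ammonia attacks the activated lactone carbonyl and phenoxide leaves, opening the ring; any methyl ester formed by methanolysis converges on the same amide.

Step 2
Reactants: 2 3-(2-hydroxyphenyl)propanamide
Product: 3 3-[2-(tert-butyldimethylsilyloxy)phenyl]propanamide
Conditions: t-BuMe2SiCl, imidazole, DMF, rt
Reagents that add atoms: tert-butyldimethylsilyl chloride, CC(C)(C)[Si](C)(C)Cl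
Why: Imidazole-mediated silylation of the phenol; the primary amide is a much poorer nucleophile, and any N- or O-silylated amide reverts on aqueous work-up.

Step 3
Reactants: 3 3-[2-(tert-butyldimethylsilyloxy)phenyl]propanamide
Product: 5 tert-butyldimethyl[2-(3,3,3-trimethoxypropyl)phenoxy]silane, via imidate triflate salt 4 (not isolated)
Conditions: MeOTf, CH2Cl2, 0 °C to rt; then MeOH (excess), rt; Et3N before concentration
Reagents that add atoms: methyl trifluoromethanesulfonate, COS(=O)(=O)C(F)(F)F; methanol, CO
Why: Hard methylating agents alkylate primary amides on oxygen, and the imidatonium salt 4 is the intermediate of a Pinner reaction, so it undergoes Pinner alcoholysis (addition of MeOH, loss of NH3 as its triflate salt, capture of the dimethoxycarbenium ion by MeOH) to the ortho ester. The triflate counter-ion cannot dealkylate 4 back to an amide as chloride does, and the medium is never more acidic than an ammonium salt, which the aryl silyl ether tolerates.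

Step 4
Reactants: 5 tert-butyldimethyl[2-(3,3,3-trimethoxypropyl)phenoxy]silane; 6 acetyl chloride
Product: 8 3-{[2-(tert-butyldimethylsilyloxy)phenyl]methyl}-4,4-dimethoxybut-3-en-2-one, via ketene dimethyl acetal 7 (not isolated)
Conditions: Me3SiOTf (1.05 equiv), i-Pr2NEt (3 equiv), CH2Cl2, −20 °C to rt; then AcCl, −78 to 0 °C
Reagents that add atoms: none
Why: Me3SiOTf silylates one methoxy group of the ortho ester, MeOSiMe3 leaves and the hindered amine deprotonates the dimethoxycarbenium ion at C3'; this is the silyl triflate/amine version of the classical 1,2-elimination of alcohol from ortho esters to ketene acetals. Ketene acetal 7 is then C-acylated at its nucleophilic carbon (C3') by AcCl, and the amine removes the proton lying between the acyl group and the carbenium centre before chloride can demethylate it, giving the push-pull alkene 8. Running both events in one flask avoids isolating 7, the most hydrolysis-prone compound of the route.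

Step 5
Reactants: 8 3-{[2-(tert-butyldimethylsilyloxy)phenyl]methyl}-4,4-dimethoxybut-3-en-2-one
Product: 9 tert-butyl{2-[2-(dimethoxymethylidene)-3-(trimethylsilyloxy)but-3-en-1-yl]phenoxy}dimethylsilane
Conditions: LiN(i-Pr)2, THF, −78 °C; Me3SiCl, −78 °C to rt; pentane, filtration
Reagents that add atoms: chlorotrimethylsilane, C[Si](C)(C)Cl
Why: Kinetic deprotonation can only occur at the acetyl methyl group (C3' is fully substituted and the C10 hydrogens are not conjugated with the carbonyl), and O-silylation of the cross-conjugated lithium dienolate gives the 2-silyloxydiene; this is the enol silylation by which the unsubstituted 4,4-dimethoxybut-3-en-2-one is converted into its diene. Non-aqueous work-up keeps the ketene acetal and the enol ether intact.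

Step 6
Reactants: 10 3-phenylpropanal; 11 ethynylmagnesium bromide
Product: 12 rac-5-phenylpent-1-yn-3-ol
Conditions: HC≡CMgBr, THF, 0 °C; then H2O/aq. NH4Cl
Reagents that add atoms: none
Why: Grignard addition of an acetylide to an aldehyde; the new carbinol stereocenter is formed without control (racemate), which is immaterial because step 7 removes it.

Step 7
Reactants: 12 rac-5-phenylpent-1-yn-3-ol
Product: 13 5-phenylpent-1-yn-3-one
Conditions: Dess–Martin periodinane, CH2Cl2, 0 °C to rt
Reagents that add atoms: none
Why: Dess–Martin oxidation of a secondary propargylic alcohol under neutral, non-aqueous conditions; no nucleophile is present that could add to the terminal ynone.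

Step 8
Reactants: 9 tert-butyl{2-[2-(dimethoxymethylidene)-3-(trimethylsilyloxy)but-3-en-1-yl]phenoxy}dimethylsilane; 13 5-phenylpent-1-yn-3-one
Product: 16 1-[3-{[2-(tert-butyldimethylsilyloxy)phenyl]methyl}-4-hydroxy-2-methoxyphenyl]-3-phenylpropan-1-one, via cyclohexa-1,4-diene cycloadduct 14 (not isolated), via aryl trimethylsilyl ether 15 (not isolated)
Conditions: toluene, 80–110 °C, Ar; then dilute aq. HCl, THF, 0 °C, brief
Reagents that add atoms: none
Why: This is a normal-electron-demand Diels–Alder reaction: the diene is a ketene acetal further activated by the C4' silyloxy group, its largest HOMO coefficient lies on the unsubstituted terminus (future C5'), and this carbon bonds to the ynone β-carbon (C6') while the acetal carbon (C2') bonds to the α-carbon (C1') in a concerted but strongly asynchronous [4+2] transition state. Ring A is thus closed as a six-membered carbocycle by suprafacial [4+2] cycloaddition, giving the cyclohexa-1,4-diene 14 with a dimethyl ketal at C2'. 14 does not persist: 1,4-elimination of methanol (methoxide from C2', hydrogen from C5') is driven by aromatization and leaves the second methoxy group as the C2' ether in 15. The aryl trimethylsilyl ether of 15, para to the ketone, is hydrolysed by brief dilute acid, whereas the more hindered tert-butyldimethylsilyl ether on ring C stays. The closest known reaction type is the cycloaddition of 1,1-dimethoxy-3-trimethylsilyloxybuta-1,3-diene with acetylenic ketones and esters, which gives 4-hydroxy-2-methoxyaryl carbonyl compounds. No stereocenter is formed. The selectivity needed is regiochemical (C5' to C6', not C5' to C1'); it is secured by the polarity match between the nucleophilic diene terminus and the electrophilic ynone β-carbon, and the benzyl group, on an internal non-bonding diene carbon, neither reverses this polarity nor blocks a bonding site and as a 2-substituent favours the reactive s-cis conformer. A stepwise Mukaiyama–Michael addition followed by ring closure would give the same connectivity, so the outcome does not depend on concertedness.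

Step 9
Reactants: 16 1-[3-{[2-(tert-butyldimethylsilyloxy)phenyl]methyl}-4-hydroxy-2-methoxyphenyl]-3-phenylpropan-1-one
Product: 17 1-{4-hydroxy-3-[(2-hydroxyphenyl)methyl]-2-methoxyphenyl}-3-phenylpropan-1-one (target)
Conditions: Bu4NF, AcOH, THF, 0 °C
Reagents that add atoms: none
Why: Fluoride cleavage of an aryl silyl ether, driven by the Si–F bond; the acetic acid buffer keeps both phenols protonated, and the ketone and the C2' methyl ether are inert.

## Compound list

1 | dihydrocoumarin (3,4-dihydro-2H-chromen-2-one) | O=C1CCc2ccccc2O1 | starting material
2 | 3-(2-hydroxyphenyl)propanamide | NC(=O)CCc1ccccc1O | intermediate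
3 | 3-[2-(tert-butyldimethylsilyloxy)phenyl]propanamide | NC(=O)CCc1ccccc1O[Si](C)(C)C(C)(C)C | intermediate
4 | methyl 3-[2-(tert-butyldimethylsilyloxy)phenyl]propanimidate, trifluoromethanesulfonate salt | COC(=[NH2+])CCc1ccccc1O[Si](C)(C)C(C)(C)C.[O-]S(=O)(=O)C(F)(F)F | intermediate (not isolated)
5 | tert-butyldimethyl[2-(3,3,3-trimethoxypropyl)phenoxy]silane | COC(CCc1ccccc1O[Si](C)(C)C(C)(C)C)(OC)OC | intermediate
6 | acetyl chloride | CC(Cl)=O | starting material
7 | tert-butyl[2-(3,3-dimethoxyprop-2-en-1-yl)phenoxy]dimethylsilane | COC(OC)=CCc1ccccc1O[Si](C)(C)C(C)(C)C | intermediate (not isolated)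
8 | 3-{[2-(tert-butyldimethylsilyloxy)phenyl]methyl}-4,4-dimethoxybut-3-en-2-one | CC(=O)C(Cc1ccccc1O[Si](C)(C)C(C)(C)C)=C(OC)OC | intermediate
9 | tert-butyl{2-[2-(dimethoxymethylidene)-3-(trimethylsilyloxy)but-3-en-1-yl]phenoxy}dimethylsilane | COC(OC)=C(Cc1ccccc1O[Si](C)(C)C(C)(C)C)C(=C)O[Si](C)(C)C | intermediate
10 | 3-phenylpropanal | O=CCCc1ccccc1 | starting material
11 | ethynylmagnesium bromide | C#C[Mg]Br | starting material
12 | rac-5-phenylpent-1-yn-3-ol | C#CC(O)CCc1ccccc1 | intermediate
13 | 5-phenylpent-1-yn-3-one | C#CC(=O)CCc1ccccc1 | intermediate
14 | 1-[5-{[2-(tert-butyldimethylsilyloxy)phenyl]methyl}-6,6-dimethoxy-4-(trimethylsilyloxy)cyclohexa-1,4-dien-1-yl]-3-phenylpropan-1-one | COC1(OC)C(C(=O)CCc2ccccc2)=CCC(O[Si](C)(C)C)=C1Cc1ccccc1O[Si](C)(C)C(C)(C)C | intermediate (not isolated)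
15 | 1-[3-{[2-(tert-butyldimethylsilyloxy)phenyl]methyl}-2-methoxy-4-(trimethylsilyloxy)phenyl]-3-phenylpropan-1-one | COc1c(C(=O)CCc2ccccc2)ccc(O[Si](C)(C)C)c1Cc1ccccc1O[Si](C)(C)C(C)(C)C | intermediate (not isolated)
16 | 1-[3-{[2-(tert-butyldimethylsilyloxy)phenyl]methyl}-4-hydroxy-2-methoxyphenyl]-3-phenylpropan-1-one | COc1c(C(=O)CCc2ccccc2)ccc(O)c1Cc1ccccc1O[Si](C)(C)C(C)(C)C | intermediate
17 | 1-{4-hydroxy-3-[(2-hydroxyphenyl)methyl]-2-methoxyphenyl}-3-phenylpropan-1-one | COc1c(C(=O)CCc2ccccc2)ccc(O)c1Cc1ccccc1O | target

## Step count and least certain steps

Total: 9 steps. Longest linear sequence: 7 steps (steps 1, 2, 3, 4, 5, 8, 9); the ynone branch is 2 steps (6, 7).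

**Step 8 (key step).** The cycloaddition of the internally substituted diene may be slow. Thermal oligomerization of the terminal ynone, [2+2] addition at the ketene acetal double bond, or protodesilylation of the dienol ether by adventitious acid could then consume the partners first. The fallback sets out from 9 and comes back at 17. 9 is heated with a large excess of commercial but-3-yn-2-one, a small volatile dienophile that can be used almost as co-solvent. The same cycloaddition, loss of methanol and acidic work-up should give 1-[3-{[2-(tert-butyldimethylsilyloxy)phenyl]methyl}-4-hydroxy-2-methoxyphenyl]ethan-1-one F1. Claisen–Schmidt condensation of this methyl ketone with benzaldehyde (KOH, EtOH), during which the ring C silyl ether is also lost, should give (E)-1-{4-hydroxy-3-[(2-hydroxyphenyl)methyl]-2-methoxyphenyl}-3-phenylprop-2-en-1-one F2. Hydrogenation of the chalcone double bond (H2, RhCl(PPh3)3) then gives 17.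

**Step 3.** N-methylation of the primary amide may compete. The alcoholysis of the imidate salt may also stall, because the soluble ammonium triflate does not pull the equilibrium as a precipitating salt would, and the long exposure could slowly cleave the aryl silyl ether. The fallback sets out from 3 and comes back at 5. Dehydration of 3 (trifluoroacetic anhydride, Et3N) gives 3-[2-(tert-butyldimethylsilyloxy)phenyl]propanenitrile F3. A classical Pinner reaction (HCl gas, one equivalent of MeOH, Et2O, 0 °C, short exposure) gives methyl 3-[2-(tert-butyldimethylsilyloxy)phenyl]propanimidate hydrochloride F4. Stirring this in MeOH/hexane precipitates NH4Cl and gives 5.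

**Step 4.** 7 may attack the dimethoxycarbenium ion from which it is formed (self-condensation) or be reprotonated by the ammonium salts. After acylation, chloride-induced O-demethylation of the carbenium intermediate would give a β-keto ester, which is a dead end. The fallback sets out from 3 and comes back at 16; it replaces the elimination by the deprotonation of a thionoester.
- 3 is methylated as in step 3, and the imidate salt is treated with H2S in pyridine to give O-methyl 3-[2-(tert-butyldimethylsilyloxy)phenyl]propanethioate F5.
- LiN(i-Pr)2 and then MeI alkylate the thioenolate on sulfur, giving the ketene O,S-acetal tert-butyl{2-[3-methoxy-3-(methylsulfanyl)prop-2-en-1-yl]phenoxy}dimethylsilane F6 as a mixture of geometric isomers.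
- C-acetylation (AcCl, Et3N) gives 3-{[2-(tert-butyldimethylsilyloxy)phenyl]methyl}-4-methoxy-4-(methylsulfanyl)but-3-en-2-one F7.
- Enol silylation as in step 5 gives tert-butyl{2-[2-(methoxy(methylsulfanyl)methylidene)-3-(trimethylsilyloxy)but-3-en-1-yl]phenoxy}dimethylsilane F8.
- Cycloaddition of F8 with 13 should aromatize by loss of methanethiol, the better leaving group, so the methoxy group stays on C2'. Acidic work-up then gives 16.

**Step 5.** The trimethylsilyl dienol ether may be lost hydrolytically or thermally during isolation, and the amide base may deprotonate C10 instead. The fallback sets out from 8 and comes back at 17. Soft enolization of 8 (t-BuMe2SiOTf, Et3N, CH2Cl2, 0 °C) needs no strong base and should give the sturdier dienol ether tert-butyl({3-[(2-{[tert-butyl(dimethyl)silyl]oxy}phenyl)methyl]-4,4-dimethoxybuta-1,3-dien-2-yl}oxy)dimethylsilane F9. Cycloaddition of F9 with 13 under the conditions of step 8, without the acid treatment, gives 1-[4-(tert-butyldimethylsilyloxy)-3-{[2-(tert-butyldimethylsilyloxy)phenyl]methyl}-2-methoxyphenyl]-3-phenylpropan-1-one F10. Bu4NF (excess, AcOH buffer) removes both silyl groups and gives 17.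

## Further compounds

F1 | step 8 | 1-[3-{[2-(tert-butyldimethylsilyloxy)phenyl]methyl}-4-hydroxy-2-methoxyphenyl]ethan-1-one | COc1c(C(C)=O)ccc(O)c1Cc1ccccc1O[Si](C)(C)C(C)(C)C
F2 | step 8 | (E)-1-{4-hydroxy-3-[(2-hydroxyphenyl)methyl]-2-methoxyphenyl}-3-phenylprop-2-en-1-one | COc1c(C(=O)/C=C/c2ccccc2)ccc(O)c1Cc1ccccc1O
F3 | step 3 | 3-[2-(tert-butyldimethylsilyloxy)phenyl]propanenitrile | N#CCCc1ccccc1O[Si](C)(C)C(C)(C)C
F4 | step 3 | methyl 3-[2-(tert-butyldimethylsilyloxy)phenyl]propanimidate hydrochloride | COC(=[NH2+])CCc1ccccc1O[Si](C)(C)C(C)(C)C.[Cl-]
F5 | step 4 | O-methyl 3-[2-(tert-butyldimethylsilyloxy)phenyl]propanethioate | COC(=S)CCc1ccccc1O[Si](C)(C)C(C)(C)C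
F6 | step 4 | tert-butyl{2-[3-methoxy-3-(methylsulfanyl)prop-2-en-1-yl]phenoxy}dimethylsilane (mixture of geometric isomers) | COC(SC)=CCc1ccccc1O[Si](C)(C)C(C)(C)C
F7 | step 4 | 3-{[2-(tert-butyldimethylsilyloxy)phenyl]methyl}-4-methoxy-4-(methylsulfanyl)but-3-en-2-one (mixture of geometric isomers) | CC(=O)C(Cc1ccccc1O[Si](C)(C)C(C)(C)C)=C(OC)SC
F8 | step 4 | tert-butyl{2-[2-(methoxy(methylsulfanyl)methylidene)-3-(trimethylsilyloxy)but-3-en-1-yl]phenoxy}dimethylsilane (mixture of geometric isomers) | COC(SC)=C(Cc1ccccc1O[Si](C)(C)C(C)(C)C)C(=C)O[Si](C)(C)C
F9 | step 5 | tert-butyl({3-[(2-{[tert-butyl(dimethyl)silyl]oxy}phenyl)methyl]-4,4-dimethoxybuta-1,3-dien-2-yl}oxy)dimethylsilane | COC(OC)=C(Cc1ccccc1O[Si](C)(C)C(C)(C)C)C(=C)O[Si](C)(C)C(C)(C)C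
F10 | step 5 | 1-[4-(tert-butyldimethylsilyloxy)-3-{[2-(tert-butyldimethylsilyloxy)phenyl]methyl}-2-methoxyphenyl]-3-phenylpropan-1-one | COc1c(C(=O)CCc2ccccc2)ccc(O[Si](C)(C)C(C)(C)C)c1Cc1ccccc1O[Si](C)(C)C(C)(C)C
A1 | alternative 1 | 1-[2-methoxy-4-(methoxymethoxy)-3-{[2-(methoxymethoxy)phenyl]methyl}phenyl]-3-phenylpropan-1-one | COCOc1ccc(C(=O)CCc2ccccc2)c(OC)c1Cc1ccccc1OCOC
A2 | alternative 1 | 1-iodo-2-methoxy-4-(methoxymethoxy)-3-{[2-(methoxymethoxy)phenyl]methyl}benzene | COCOc1ccc(I)c(OC)c1Cc1ccccc1OCOC
A3 | alternative 1 | 9-(2-phenylethyl)-9-borabicyclo[3.3.1]nonane | C(Cc1ccccc1)B1C2CCCC1CCC2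
A4 | alternative 1 | carbon monoxide | [C-]#[O+]
A5 | alternative 2 | rac-6-[1-(tert-butyldimethylsilyloxy)-3-phenylpropyl]-3-(triisopropylsilyloxy)-2-{[2-(triisopropylsilyloxy)phenyl]methyl}phenol | Oc1c(C(CCc2ccccc2)O[Si](C)(C)C(C)(C)C)ccc(O[Si](C(C)C)(C(C)C)C(C)C)c1Cc1ccccc1O[Si](C(C)C)(C(C)C)C(C)C
A6 | alternative 2 | rac-(E)-5-(tert-butyldimethylsilyloxy)-1-diazo-7-phenylhept-3-en-2-one | [N-]=[N+]=CC(=O)/C=C/C(CCc1ccccc1)O[Si](C)(C)C(C)(C)C
A7 | alternative 2 | triisopropyl[(3-{2-[(triisopropylsilyl)oxy]phenyl}prop-1-yn-1-yl)oxy]silane | CC(C)[Si](OC#CCc1ccccc1O[Si](C(C)C)(C(C)C)C(C)C)(C(C)C)C(C)C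
A8 | alternative 3 | 1-[3-{[2-(benzyloxy)phenyl]methyl}-4-hydroxy-2-methoxyphenyl]-3-phenylpropan-1-one | COc1c(C(=O)CCc2ccccc2)ccc(O)c1Cc1ccccc1OCc1ccccc1
A9 | alternative 3 | 3-{[2-(benzyloxy)phenyl]methyl}-4-methoxy-5-(3-phenylpropanoyl)-2H-pyran-2-one | COc1c(C(=O)CCc2ccccc2)coc(=O)c1Cc1ccccc1OCc1ccccc1
A10 | alternative 3 | 1,1-bis(trimethylsilyloxy)ethene | C=C(O[Si](C)(C)C)O[Si](C)(C)C
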